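All constants were chosen freely; the rest is arithmetic.

Early on, precatalyst releases free catalyst at 0.55 /min per precatalyst, while free catalyst is captured far faster, at 78 /min by starting material and 58 /min by impurity, so I expect it to hold little.

starting material 0.50 M; partner 0.800 equiv; precatalyst 15 mol%; impurity 42 mM

    precatalyst → free catalyst (k1 = 0.0092 /s)
    catalyst intermediate B → free catalyst + product (k2 = 0.28 /s)
    free catalyst + impurity → spent catalyst (k3 = 23 /M/s)
    starting material + free catalyst → catalyst intermediate A (k4 = 2.6 /M/s)
    partner + catalyst intermediate A ⇌ catalyst intermediate B (K5 = 1.3 /M, k5 = 0.27 /M/s)

- the form that holds most of the catalyst when 10% of the starting material are converted (catalyst intermediate A / catalyst intermediate B / free catalyst / spent catalyst / precatalyst)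
- its share of the catalyst then

Those two captures give my quantity: the selectivity factor 8.85, how many times faster free catalyst takes impurity than starting material at equal concentrations. Both losses run through free catalyst, so time drops out: the fraction of impurity left is the fraction of starting material left, raised to that factor. At 10% conversion, 39.4% of the impurity remains. Its charge is 56.0% of the catalyst charge, so spent catalyst holds 33.9% of the catalyst.

That leaves 66.1% for precatalyst, the little free catalyst and the working forms, intermediates A and B. But the conversion equals 66.7% of the catalyst charge, more than that, so the working forms must turn over. With B steady and partner as charged, they turn over at 3.05 /min. I try the precatalyst half-life, 1.26 min. If the working forms grow linearly, they must reach 22.9%, leaving 43.2% as precatalyst, whereas decay leaves half. The answer lies between these, so I commit to precatalyst, ahead of spent catalyst.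

The forecast also says precatalyst, at 47%, and starts from the same split: “Free catalyst partitions between starting material and impurity”.

The flask gives precatalyst at 46.3%. Spent catalyst stands beside it at 33.9%. At 2.50 min, starting material stands at 79.5%, and the factor turns that into 13.1% of the impurity left, where the flask holds 13.1%. The same figure puts spent catalyst at 48.6% of the catalyst, where the flask holds 48.7%.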